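**Strategy.** Ring C (the pyran-4-one) is cut across two bonds at once, O1–C2 and C3–C4. The tetrasubstituted C2=C3 unit is then an internal alkyne that already carries ring B and the C3 prenyl group, and C4 is the formyl carbon of a salicylaldehyde. One rhodium-catalysed oxidative formyl C–H/O–H [4+2] annulation joins both halves, closes ring C and fixes the crowded 2-aryl-3-prenyl pattern. Its precursors are a skipped aryl enyne and a phloroglucinaldehyde whose prenyl group sits between two MOM ethers (placed by a para-Claisen–Cope shift) and whose single free ortho hydroxyl becomes O1, so that C6 rather than C8 prenylation is built in.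

Key step: step 7

Remark on the chemistry: the target has no stereocentre and no stereogenic double bond (both alkenes end in CMe2). It is achiral, so the request for a single enantiomer needs no stereocontrol. The transient stereocentres in 6 and 7 vanish on aromatisation.

Step 1
Reactants: 1 2,4,6-trihydroxybenzaldehyde; 2 chloromethyl methyl ether (MOMCl)
Product: 3 2-hydroxy-4,6-bis(methoxymethoxy)benzaldehyde
Conditions: MOMCl (2.1 equiv), i-Pr2NEt (2.5 equiv), CH2Cl2, 0 °C → rt
Reagents that add atoms: chloromethyl methyl ether (2), COCCl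
Why: Williamson-type MOM protection in which the 4-hydroxyl and one of the two equivalent ortho hydroxyls react, while the last hydroxyl stays locked in a hydrogen bond to the formyl oxygen, so only one bis-ether is expected.

Step 2
Reactants: 3 2-hydroxy-4,6-bis(methoxymethoxy)benzaldehyde; 4 prenyl bromide (1-bromo-3-methylbut-2-ene)
Product: 5 2,4-bis(methoxymethoxy)-6-(3-methylbut-2-enyloxy)benzaldehyde
Conditions: prenyl bromide, K2CO3, DMF, rt
Reagents that add atoms: prenyl bromide (4), CC(C)=CCBr
Why: Williamson ether synthesis, in which carbonate in a dipolar aprotic solvent opens the chelate and the phenoxide oxygen displaces the primary allylic bromide by SN2.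

Step 3
Reactants: 5 2,4-bis(methoxymethoxy)-6-(3-methylbut-2-enyloxy)benzaldehyde
Product: 8 6-hydroxy-2,4-bis(methoxymethoxy)-3-(3-methylbut-2-enyl)benzaldehyde, via ortho-dienone 6 (not isolated), via para-dienone 7 (not isolated)
Conditions: PhNEt2, 200 °C, Ar
Reagents that add atoms: none
Why: Tandem aromatic Claisen–Cope (para-Claisen) rearrangement, in which the first [3,3] shift puts the reversed prenyl unit on the only free ortho carbon (6), steric compression next to the MOM ether drives a second [3,3] shift to the para carbon between the two MOM ethers (7), and enolisation gives 8 with a normal prenyl group and the freed hydroxyl where O1 is needed.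

Step 4
Reactants: 9 2,4-dihydroxybenzaldehyde; 2 chloromethyl methyl ether (MOMCl)
Product: 10 2,4-bis(methoxymethoxy)benzaldehyde
Conditions: NaH (2.5 equiv), MOMCl (2.5 equiv), DMF, 0 °C → rt
Reagents that add atoms: chloromethyl methyl ether (2), COCCl
Why: Williamson-type MOM protection with full deprotonation by NaH, which also engages the chelated 2-hydroxyl.

Step 5
Reactants: 10 2,4-bis(methoxymethoxy)benzaldehyde; 11 dimethyl (1-diazo-2-oxopropyl)phosphonate
Product: 13 1-ethynyl-2,4-bis(methoxymethoxy)benzene, via diazoalkene 12 (not isolated)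
Conditions: 11, K2CO3, MeOH, rt
Reagents that add atoms: dimethyl (1-diazo-2-oxopropyl)phosphonate (11), CC(=O)C(=[N+]=[N-])P(=O)(OC)OC
Why: Ohira–Bestmann variant of the Seyferth–Gilbert homologation, in which methanolysis of 11 frees the diazomethylphosphonate anion, its Horner–Wadsworth–Emmons-type addition to 10 gives diazoalkene 12, and loss of N2 with a 1,2-hydride shift gives the alkyne under conditions that leave MOM ethers intact.

Step 6
Reactants: 13 1-ethynyl-2,4-bis(methoxymethoxy)benzene; 4 prenyl bromide
Product: 14 1-(5-methylhex-4-en-1-yn-1-yl)-2,4-bis(methoxymethoxy)benzene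
Conditions: prenyl bromide, CuI (10 mol %), Bu4NI (10 mol %), K2CO3, DMF, rt
Reagents that add atoms: prenyl bromide (4), CC(C)=CCBr
Why: Copper-catalysed allylic alkynylation (copper acetylide SN2 on a primary allylic bromide), which should form the bond at the unhindered CH2 terminus and give the skipped 1,4-enyne under a base too weak to isomerise it.

Step 7
Reactants: 8 6-hydroxy-2,4-bis(methoxymethoxy)-3-(3-methylbut-2-enyl)benzaldehyde; 14 1-(5-methylhex-4-en-1-yn-1-yl)-2,4-bis(methoxymethoxy)benzene
Product: 15 2-[2,4-bis(methoxymethoxy)phenyl]-5,7-bis(methoxymethoxy)-3,6-bis(3-methylbut-2-enyl)-4H-chromen-4-one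
Conditions: [RhCl(cod)]2 (2.5 mol %), 1,2,3,4-tetraphenylcyclopenta-1,3-diene (10 mol %), Cu(OAc)2·H2O (2.2 equiv), o-xylene, 120 °C, N2
Reagents that add atoms: none
Why: The phenoxide of 8 binds Rh(III), acetate-assisted cleavage of the formyl C–H bond gives a five-membered acyl-rhodacycle, 14 inserts syn into the Rh–acyl bond to give a seven-membered rhodacycle, C–O reductive elimination releases 15, and Cu(II) returns Rh(I) to Rh(III). The closest known reaction type is the rhodium/copper oxidative annulation of salicylaldehydes with internal alkynes to 2,3-disubstituted chromones. Ring C closes as a formal [4+2] union (O1, C8a, C4a and C4 from 8; C2 and C3 from 14), with C3–C4 formed by migratory insertion and O1–C2 by reductive elimination at the metal, so no 5-exo/6-endo competition (aurone versus flavone) arises. No stereocentre is formed. The step needs one orientation of the unsymmetrical alkyne: the aryl-bearing carbon should end up on rhodium (conjugative stabilisation of the Rh–C bond, larger group next to the metal, possible contact of the ortho MOM oxygen), so that the CH2-bearing carbon bonds to the acyl carbon and the 2-aryl-3-prenyl pattern results. Site selectivity (C6 over C8 prenyl) rests on the single free hydroxyl of 8, and chemoselectivity rests on the poor binding of the trisubstituted prenyl alkenes and on syn insertion, which holds the C3 side chain trans to rhodium and out of reach of a second insertion.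

Step 8
Reactants: 15 2-[2,4-bis(methoxymethoxy)phenyl]-5,7-bis(methoxymethoxy)-3,6-bis(3-methylbut-2-enyl)-4H-chromen-4-one
Product: 16 cudraflavone C, 2-(2,4-dihydroxyphenyl)-5,7-dihydroxy-3,6-bis(3-methylbut-2-enyl)-4H-chromen-4-one
Conditions: conc. HCl (cat.), MeOH, 45 °C
Reagents that add atoms: none
Why: Acid-catalysed acetal exchange (methanolysis of four aryl MOM ethers), a common closing operation for prenylated flavonoids, which at low acid strength and mild temperature should outrun protonation of the trisubstituted alkenes.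

**Compound list**
1 | 2,4,6-trihydroxybenzaldehyde | O=Cc1c(O)cc(O)cc1O | starting material
2 | chloromethyl methyl ether (MOMCl) | COCCl | starting material
3 | 2-hydroxy-4,6-bis(methoxymethoxy)benzaldehyde | O=Cc1c(O)cc(OCOC)cc1OCOC | intermediate
4 | prenyl bromide (1-bromo-3-methylbut-2-ene) | CC(C)=CCBr | starting material
5 | 2,4-bis(methoxymethoxy)-6-(3-methylbut-2-enyloxy)benzaldehyde | O=Cc1c(OCC=C(C)C)cc(OCOC)cc1OCOC | intermediate
6 | ortho-dienone, 2,4-bis(methoxymethoxy)-5-(2-methylbut-3-en-2-yl)-6-oxocyclohexa-1,3-diene-1-carbaldehyde (racemic, transient) | O=CC1=C(OCOC)C=C(OCOC)C(C(C)(C)C=C)C1=O | intermediate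
7 | para-dienone, 2,4-bis(methoxymethoxy)-3-(3-methylbut-2-enyl)-6-oxocyclohexa-1,4-diene-1-carbaldehyde (racemic, transient) | O=CC1=C(OCOC)C(CC=C(C)C)C(OCOC)=CC1=O | intermediate
8 | 6-hydroxy-2,4-bis(methoxymethoxy)-3-(3-methylbut-2-enyl)benzaldehyde | O=Cc1c(O)cc(OCOC)c(CC=C(C)C)c1OCOC | intermediate
9 | 2,4-dihydroxybenzaldehyde | O=Cc1ccc(O)cc1O | starting material
10 | 2,4-bis(methoxymethoxy)benzaldehyde | O=Cc1ccc(OCOC)cc1OCOC | intermediate
11 | dimethyl (1-diazo-2-oxopropyl)phosphonate | CC(=O)C(=[N+]=[N-])P(=O)(OC)OC | starting material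
12 | diazoalkene, 1-(2-diazoethenyl)-2,4-bis(methoxymethoxy)benzene | COCOc1ccc(C=C=[N+]=[N-])c(OCOC)c1 | intermediate
13 | 1-ethynyl-2,4-bis(methoxymethoxy)benzene | C#Cc1ccc(OCOC)cc1OCOC | intermediate
14 | 1-(5-methylhex-4-en-1-yn-1-yl)-2,4-bis(methoxymethoxy)benzene | CC(C)=CCC#Cc1ccc(OCOC)cc1OCOC | intermediate
15 | 2-[2,4-bis(methoxymethoxy)phenyl]-5,7-bis(methoxymethoxy)-3,6-bis(3-methylbut-2-enyl)-4H-chromen-4-one | CC(C)=CCc1c(OCOC)cc2oc(-c3ccc(OCOC)cc3OCOC)c(CC=C(C)C)c(=O)c2c1OCOC | intermediate
16 | cudraflavone C | CC(C)=CCc1c(O)cc2oc(-c3ccc(O)cc3O)c(CC=C(C)C)c(=O)c2c1O | target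

**Total step count:** 8. **Longest linear sequence:** 5 steps (1, 2, 3, 7, 8 or 4, 5, 6, 7, 8).

**Steps most likely to fail**

Step 7. Several processes could compete:
- slow insertion of the ortho-substituted, hindered alkyne;
- decarbonylation of the acyl-rhodium species;
- metal- or acetate-induced isomerisation of the skipped enyne to a conjugated system;
- erosion of the insertion orientation.

The fallback builds ring C stepwise and adds the C3 prenyl group last. It sets out from 8 and 13 and comes back at 15. Excess lithium acetylide of 13 (n-BuLi, THF, −78 → 0 °C) is added to 8 to give the racemic propargylic alcohol F1. MnO2 oxidation gives the o-hydroxyaryl ynone F2. DMAP-catalysed 6-endo oxa-Michael cyclisation in DMF gives the 3-unsubstituted flavone F3. C3 lithiation with LDA at −78 °C and an iodine quench give the 3-iodoflavone F4. Stille coupling with tributyl(3-methylbut-2-enyl)stannane (Pd(0), LiCl, DMF) gives 15.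

Step 3. The rearrangement may stop after the first [3,3] shift by enolisation. The ether may also fragment with loss of isoprene, or the ipso shift may lead to deformylation. The fallback places the prenyl group by directed metalation on a symmetric arene and adds the formyl group last. It sets out from 2 and 4, used on commercial phloroglucinol, and comes back at 8. Bis-protection with 2 (i-Pr2NEt, CH2Cl2) gives 3,5-bis(methoxymethoxy)phenol F5. TIPSCl/imidazole gives the silyl ether F6. Directed ortho-metalation between the two MOM ethers (n-BuLi, THF, 0 °C), followed by CuBr·SMe2 (cat.) and 4, gives the 4-prenyl arene F7. TBAF gives the symmetric 3,5-bis(methoxymethoxy)-4-(3-methylbut-2-enyl)phenol F8. Its two ortho positions are equivalent, so magnesium-mediated ortho-formylation (MgCl2, Et3N, paraformaldehyde, MeCN, reflux; Casnati–Skattebøl) can lead only to 8.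

Step 8. The liberated 5-, 7- or 2'-hydroxyls may add to the protonated prenyl alkenes (chroman-type ring closure) faster than the last MOM group leaves. The fallback avoids Brønsted acid by exchanging the protecting groups. It sets out from 15 and comes back at 16. TESOTf and 2,2'-bipyridyl in CH2Cl2 at 0 °C convert the aryl MOM ethers into the tetrakis(triethylsilyl) ether F9. This is cleaved with AcOH-buffered TBAF in THF at 0 °C to give 16.

**Further compounds**
F1 | step 7 | 1-[6-hydroxy-2,4-bis(methoxymethoxy)-3-(3-methylbut-2-enyl)phenyl]-3-[2,4-bis(methoxymethoxy)phenyl]prop-2-yn-1-ol (racemic) | OC(C#Cc1ccc(OCOC)cc1OCOC)c1c(O)cc(OCOC)c(CC=C(C)C)c1OCOC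
F2 | step 7 | 1-[6-hydroxy-2,4-bis(methoxymethoxy)-3-(3-methylbut-2-enyl)phenyl]-3-[2,4-bis(methoxymethoxy)phenyl]prop-2-yn-1-one | O=C(C#Cc1ccc(OCOC)cc1OCOC)c1c(O)cc(OCOC)c(CC=C(C)C)c1OCOC
F3 | step 7 | 2-[2,4-bis(methoxymethoxy)phenyl]-5,7-bis(methoxymethoxy)-6-(3-methylbut-2-enyl)-4H-chromen-4-one | CC(C)=CCc1c(OCOC)cc2oc(-c3ccc(OCOC)cc3OCOC)cc(=O)c2c1OCOC
F4 | step 7 | 2-[2,4-bis(methoxymethoxy)phenyl]-3-iodo-5,7-bis(methoxymethoxy)-6-(3-methylbut-2-enyl)-4H-chromen-4-one | CC(C)=CCc1c(OCOC)cc2oc(-c3ccc(OCOC)cc3OCOC)c(I)c(=O)c2c1OCOC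
F5 | step 3 | 3,5-bis(methoxymethoxy)phenol | Oc1cc(OCOC)cc(OCOC)c1
F6 | step 3 | [3,5-bis(methoxymethoxy)phenoxy]triisopropylsilane | CC(C)[Si](Oc1cc(OCOC)cc(OCOC)c1)(C(C)C)C(C)C
F7 | step 3 | [3,5-bis(methoxymethoxy)-4-(3-methylbut-2-enyl)phenoxy]triisopropylsilane | CC(C)=CCc1c(OCOC)cc(O[Si](C(C)C)(C(C)C)C(C)C)cc1OCOC
F8 | step 3 | 3,5-bis(methoxymethoxy)-4-(3-methylbut-2-enyl)phenol | CC(C)=CCc1c(OCOC)cc(O)cc1OCOC
F9 | step 8 | cudraflavone C tetrakis(triethylsilyl) ether | CC(C)=CCc1c(O[Si](CC)(CC)CC)cc2oc(-c3ccc(O[Si](CC)(CC)CC)cc3O[Si](CC)(CC)CC)c(CC=C(C)C)c(=O)c2c1O[Si](CC)(CC)CC
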